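The whole plan rests on reading the pyran ring as a masked coumarin. Quaternary C2 is bonded to O1, two methyl groups and the C3=C4 alkene, so it has the connectivity of a lactone carbonyl that has accepted two methyl nucleophiles. Methyllithium therefore makes both C2–CH3 bonds in one operation on 5,7-bis(methoxymethoxy)-8-prenylcoumarin. This opens the lactone to a Z-configured tertiary allylic alcohol, and the liberated phenol (former O1) later recloses the pyran. The precursor already carries the prenyl group at C8, placed by a Claisen shift from O7. It also carries two MOM ethers flanking C6–H, which afterwards guide lithiation for attaching the 4-hydroxybenzoyl group.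

Key step: step 6

Remark on the chemistry: the target has no stereocentre and its only ring alkene is geometrically locked, so it is achiral and there is no enantiomer to select. The route therefore only has to control constitution. The stereochemical elements on the way are one Z alkene and two transient racemic centres, both erased. Coumarin/chromene numbering (O1, C2 … C8a) is used throughout.

Step 1
Reactants: 1 phloroglucinol; 2 ethyl propiolate
Product: 3 5,7-dihydroxy-2H-chromen-2-one (5,7-dihydroxycoumarin)
Conditions: ZnCl2 (1 equiv), neat, 90–100 °C; dilute aq. HCl work-up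
Reagents that add atoms: none
Why: Pechmann-type condensation in which the Lewis acid activates the ynoate for attack by the very electron-rich, threefold-symmetric arene and a neighbouring phenol lactonises with loss of ethanol, so only one coumarin can form.

Step 2
Reactants: 3 5,7-dihydroxycoumarin; 4 3-chloro-3-methylbut-1-yne
Product: 5 5-hydroxy-7-[(2-methylbut-3-yn-2-yl)oxy]-2H-chromen-2-one
Conditions: 4 (1.05 equiv), DBU (1.1 equiv), CuCl2·2H2O (1 mol %), MeCN–DMF, −5 → 0 °C, N2
Reagents that add atoms: none
Why: Copper-catalysed propargylic etherification with a tertiary propargyl chloride, run with one equivalent of base so that the more acidic and unhindered 7-OH (para to C4a, vinylogous to the lactone carbonyl) should react in preference to the 5-OH, which is crowded by the peri C4–H.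

Step 3
Reactants: 5 5-hydroxy-7-[(2-methylbut-3-yn-2-yl)oxy]coumarin
Product: 6 5-hydroxy-7-[(2-methylbut-3-en-2-yl)oxy]-2H-chromen-2-one
Conditions: H2 (1 atm), Lindlar catalyst, quinoline, EtOAc, rt, stopped after 1 equiv H2
Reagents that add atoms: none
Why: Lindlar semi-hydrogenation, in which the poisoned palladium surface reduces the terminal alkyne much faster than the resulting vinyl group or the conjugated C3=C4 bond.

Step 4
Reactants: 6 5-hydroxy-7-[(2-methylbut-3-en-2-yl)oxy]coumarin
Product: 8 5,7-dihydroxy-8-(3-methylbut-2-en-1-yl)-2H-chromen-2-one, via C8-prenyl cyclohexadienone 7 (not isolated)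
Conditions: PhNEt2, 130–140 °C, Ar
Reagents that add atoms: none
Why: Aromatic Claisen rearrangement ([3,3] shift, then tautomerisation of the racemic dienone) that inverts the tertiary allyl ether into a linear prenyl group and should go to C8 because the C7–C8 bond of the coumarin nucleus has the higher double-bond character, as is the rule for 7-allyloxycoumarins, while the basic solvent suppresses acid-induced loss of the allyl group and chroman formation.

Step 5
Reactants: 8 5,7-dihydroxy-8-prenylcoumarin; 9 chloromethyl methyl ether
Product: 10 5,7-bis(methoxymethoxy)-8-(3-methylbut-2-en-1-yl)-2H-chromen-2-one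
Conditions: MOMCl (3 equiv), i-Pr2NEt (4 equiv), CH2Cl2–DMF, 0 °C → rt
Reagents that add atoms: chloromethyl methyl ether (9), COCCl
Why: MOM protection (O-alkylation of both acidic phenols under amine base) leaves the lactone and prenyl group untouched, removes the acidic protons that would quench methyllithium and installs the directing groups needed in step 8.

Step 6
Reactants: 10 5,7-bis(methoxymethoxy)-8-prenylcoumarin; 11 methyllithium
Product: 13 2-[(Z)-3-hydroxy-3-methylbut-1-en-1-yl]-3,5-bis(methoxymethoxy)-6-(3-methylbut-2-en-1-yl)phenol, via lithium Z-enone phenoxide 12 (not isolated)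
Conditions: MeLi (3 equiv, Et2O solution), THF, −78 → 0 °C; cold pH 7 aqueous quench; product handled on base-washed silica or used crude
Reagents that add atoms: methyllithium (11), [Li]C
Why: The first methyllithium attacks the lactone carbonyl C2, the tetrahedral alkoxide collapses with expulsion of the C8a phenoxide to give 12, and the second methyllithium adds to the ketone carbonyl of 12, so both C2–CH3 bonds exist before the quench. The closest known reaction type is the classical double 1,2-addition of methyl Grignard or methyllithium reagents to coumarins, which gives o-(3-hydroxy-3-methylbut-1-enyl)phenols. No ring is closed (the lactone ring is opened) and no stereocentre is created; the Z geometry of the former C3=C4 bond is inherited from the ring and should persist because nothing in the cold basic medium allows rotation about it. The step needs 1,2- rather than 1,4-addition at both stages and addition rather than enolisation of the methyl ketone; a small, hard organolithium at low temperature favours carbonyl attack, and the 5- and 7-alkoxy groups, together with the phenoxide in 12, feed electron density into C4 and make it a poor acceptor. MOM ethers, the prenyl group and C6–H are inert to methyllithium at these temperatures, and the neutral quench avoids uncontrolled loss of water.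

Step 7
Reactants: 13 Z-allylic tertiary alcohol phenol
Product: 14 5,7-bis(methoxymethoxy)-2,2-dimethyl-8-(3-methylbut-2-en-1-yl)-2H-chromene
Conditions: PPTS (10 mol %), CH2Cl2, rt
Reagents that add atoms: none
Why: Acid-catalysed cyclodehydration in which the tertiary allylic alcohol, conjugated with the electron-rich ring, ionises under very weak acid to an o-quinone-methide-like cation that the neighbouring free phenol captures (six-membered C–O closure, equivalent to an oxa-6π electrocyclisation), and since only the former O1 is unprotected a single chromene can form while MOM ethers and the prenyl group survive PPTS in an aprotic solvent.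

Step 8
Reactants: 14 bis-MOM prenyl chromene; 15 4-(methoxymethoxy)benzaldehyde
Product: 17 [5,7-bis(methoxymethoxy)-2,2-dimethyl-8-(3-methylbut-2-en-1-yl)-2H-chromen-6-yl][4-(methoxymethoxy)phenyl]methanol (racemic), via C6-aryllithium 16 (not isolated)
Conditions: n-BuLi (1.2 equiv), THF, 0 °C, 1 h; then 15, −78 °C → rt; H2O
Reagents that add atoms: none
Why: Directed ortho-metalation, since C6–H is the only aromatic hydrogen of ring A and lies between two chelating OMOM groups, so it should be removed faster than the allylic/benzylic hydrogens, and the aryllithium then adds to the non-enolisable aldehyde to give a carbinol centre that forms as a racemate and is erased in step 9.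

Step 9
Reactants: 17 diaryl carbinol
Product: 18 [5,7-bis(methoxymethoxy)-2,2-dimethyl-8-(3-methylbut-2-en-1-yl)-2H-chromen-6-yl][4-(methoxymethoxy)phenyl]methanone
Conditions: IBX (1.5 equiv), DMSO–THF, rt
Reagents that add atoms: none
Why: IBX oxidation of a doubly benzylic secondary alcohol under neutral conditions, which tolerates MOM acetals, the trisubstituted alkene and the chromene because no free phenol is present.

Step 10
Reactants: 18 tris-MOM benzophenone
Product: 19 vismiaphenone E, [5,7-dihydroxy-2,2-dimethyl-8-(3-methylbut-2-en-1-yl)-2H-chromen-6-yl](4-hydroxyphenyl)methanone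
Conditions: HCl (ca. 1 M, from conc. aq. HCl) in MeOH, rt → 40 °C, closely monitored
Reagents that add atoms: none
Why: Acid-catalysed acetal solvolysis (MOM cleavage) in methanol, in which the two MOM groups ortho to the ketone leave quickly and end as hydrogen-bonded phenols of low nucleophilicity, the aroyl group deactivates ring A towards protonation, and the mild temperature should spare the prenyl and chromene double bonds, as is usual for MOM-protected prenylated acylphloroglucinols.

Compound list
1 | phloroglucinol | Oc1cc(O)cc(O)c1 | starting material
2 | ethyl propiolate | CCOC(=O)C#C | starting material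
3 | 5,7-dihydroxy-2H-chromen-2-one | O=C1C=Cc2c(O)cc(O)cc2O1 | intermediate
4 | 3-chloro-3-methylbut-1-yne | CC(C)(Cl)C#C | starting material
5 | 5-hydroxy-7-[(2-methylbut-3-yn-2-yl)oxy]-2H-chromen-2-one | O=C1C=Cc2c(O)cc(OC(C)(C)C#C)cc2O1 | intermediate
6 | 5-hydroxy-7-[(2-methylbut-3-en-2-yl)oxy]-2H-chromen-2-one | O=C1C=Cc2c(O)cc(OC(C)(C)C=C)cc2O1 | intermediate
7 | 5-hydroxy-8-(3-methylbut-2-en-1-yl)-2H-chromene-2,7(8H)-dione (racemic, transient) | O=C1C=CC2=C(O1)C(CC=C(C)C)C(=O)C=C2O | intermediate
8 | 5,7-dihydroxy-8-(3-methylbut-2-en-1-yl)-2H-chromen-2-one | O=C1C=Cc2c(O)cc(O)c(CC=C(C)C)c2O1 | intermediate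
9 | chloromethyl methyl ether | COCCl | starting material
10 | 5,7-bis(methoxymethoxy)-8-(3-methylbut-2-en-1-yl)-2H-chromen-2-one | COCOc1cc(OCOC)c2C=CC(=O)Oc2c1CC=C(C)C | intermediate
11 | methyllithium | [Li]C | starting material
12 | lithium 3,5-bis(methoxymethoxy)-6-(3-methylbut-2-en-1-yl)-2-[(Z)-3-oxobut-1-en-1-yl]phenoxide | CC(=O)/C=C\c1c([O-])c(CC=C(C)C)c(OCOC)cc1OCOC.[Li+] | intermediate
13 | 2-[(Z)-3-hydroxy-3-methylbut-1-en-1-yl]-3,5-bis(methoxymethoxy)-6-(3-methylbut-2-en-1-yl)phenol | COCOc1cc(OCOC)c(/C=C\C(C)(C)O)c(O)c1CC=C(C)C | intermediate
14 | 5,7-bis(methoxymethoxy)-2,2-dimethyl-8-(3-methylbut-2-en-1-yl)-2H-chromene | COCOc1cc(OCOC)c2C=CC(C)(C)Oc2c1CC=C(C)C | intermediate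
15 | 4-(methoxymethoxy)benzaldehyde | COCOc1ccc(C=O)cc1 | starting material
16 | [5,7-bis(methoxymethoxy)-2,2-dimethyl-8-(3-methylbut-2-en-1-yl)-2H-chromen-6-yl]lithium | [Li]c1c(OCOC)c2C=CC(C)(C)Oc2c(CC=C(C)C)c1OCOC | intermediate
17 | [5,7-bis(methoxymethoxy)-2,2-dimethyl-8-(3-methylbut-2-en-1-yl)-2H-chromen-6-yl][4-(methoxymethoxy)phenyl]methanol (racemic) | COCOc1ccc(cc1)C(O)c1c(OCOC)c2C=CC(C)(C)Oc2c(CC=C(C)C)c1OCOC | intermediate
18 | [5,7-bis(methoxymethoxy)-2,2-dimethyl-8-(3-methylbut-2-en-1-yl)-2H-chromen-6-yl][4-(methoxymethoxy)phenyl]methanone | COCOc1ccc(cc1)C(=O)c1c(OCOC)c2C=CC(C)(C)Oc2c(CC=C(C)C)c1OCOC | intermediate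
19 | vismiaphenone E (achiral) | CC(C)=CCc1c(O)c(C(=O)c2ccc(O)cc2)c(O)c2c1OC(C)(C)C=C2 | target

Total step count: 10. Longest linear sequence: 10 (1 → 19).

Steps most likely to fail

Step 6.
- **What may go wrong:** methyl may be delivered in conjugate fashion to C4. The methyl ketone stage may enolise, so that the second addition stalls. Water may be lost uncontrollably during isolation.
- **Fallback:** the pyran is built by an aryl propargyl ether rearrangement instead of from the lactone. It sets out from 1 (and reuses 4 and 9) and rejoins the route at 14.
- **Course:** Phloroglucinol 1 is treated with two equivalents of 9 (i-Pr2NEt, DMF) and the statistical mixture is separated to give 3,5-bis(methoxymethoxy)phenol F1. Its sodium salt (NaH, toluene) is alkylated on carbon with prenyl bromide at one of the two equivalent ortho positions, as is known for phenoxides in non-polar media, to give 3,5-bis(methoxymethoxy)-2-(3-methylbut-2-en-1-yl)phenol F2. Copper-catalysed etherification with 4 (DBU, CuCl2, MeCN, 0 °C) gives 1,5-bis(methoxymethoxy)-3-[(2-methylbut-3-yn-2-yl)oxy]-2-(3-methylbut-2-en-1-yl)benzene F3. Heating F3 in PhNEt2 should trigger a propargyl Claisen shift to the only free ortho carbon, a 1,5-hydrogen shift and oxa-6π closure, which delivers 14.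

Step 2.
- **What may go wrong:** the two phenols may be poorly discriminated, both may be etherified, or the hindered tertiary ether may form sluggishly.
- **Fallback:** the C8–C bond is made directly instead of by O-alkylation and rearrangement. It sets out from 3 and rejoins at 8, bypassing 5, 6 and 7.
- **Course:** Acid-catalysed nuclear prenylation (Friedel–Crafts type) of 3 with 2-methylbut-3-en-2-ol and BF3·OEt2 in dioxane at rt is stopped at partial conversion. It needs no distinction between O5 and O7. Compound 8 is then separated by chromatography from material alkylated at C6 or at both carbons. This gives up selectivity for brevity and makes no compound outside the list (F0).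

Step 10.
- **What may go wrong:** the freed 7-OH may add to the prenyl double bond under acid. Methanol may add to the chromene, or the chromene ring may open and reclose, before the slowest MOM group has left.
- **Fallback:** the protecting groups are exchanged, so that the last operation is a mildly basic desilylation and no protic acid is used. It sets out from 18 and rejoins at 19.
- **Course:** TESOTf and 2,2′-bipyridyl in MeCN (0 °C → rt) convert aryl MOM ethers into aryl triethylsilyl ethers in a buffered medium, to give {2,2-dimethyl-8-(3-methylbut-2-en-1-yl)-5,7-bis[(triethylsilyl)oxy]-2H-chromen-6-yl}{4-[(triethylsilyl)oxy]phenyl}methanone F4. Catalytic K2CO3 in MeOH at rt then releases 19.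

Further compounds
F1 | step 6 | 3,5-bis(methoxymethoxy)phenol | COCOc1cc(O)cc(OCOC)c1
F2 | step 6 | 3,5-bis(methoxymethoxy)-2-(3-methylbut-2-en-1-yl)phenol | COCOc1cc(O)c(CC=C(C)C)c(OCOC)c1
F3 | step 6 | 1,5-bis(methoxymethoxy)-3-[(2-methylbut-3-yn-2-yl)oxy]-2-(3-methylbut-2-en-1-yl)benzene | COCOc1cc(OC(C)(C)C#C)c(CC=C(C)C)c(OCOC)c1
F0 | step 2 | none | none
F4 | step 10 | {2,2-dimethyl-8-(3-methylbut-2-en-1-yl)-5,7-bis[(triethylsilyl)oxy]-2H-chromen-6-yl}{4-[(triethylsilyl)oxy]phenyl}methanone | CC[Si](CC)(CC)Oc1ccc(cc1)C(=O)c1c(O[Si](CC)(CC)CC)c2C=CC(C)(C)Oc2c(CC=C(C)C)c1O[Si](CC)(CC)CC
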